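**Retrosynthetic overview**

1. Ring A is the 7-hydroxy-5-styryl dihydrobenzofuran, ring B the 6-styryl dihydrobenzofuran, ring C the 6-hydroxy dihydrobenzofuran bonded through C4 to C3 of ring B. The nine O-methyl groups and the central E-alkene are disconnected last (Mizoroki–Heck: ring-A styrene + ring-B aryl chloride).
2. The C3(ring B)–C4(ring C) bond and both C3–(3,5-dimethoxyphenyl) bonds come from decarboxylative sp3–sp2 arylations of 2-aryl-2,3-dihydrobenzofuran-3-carboxylic acids, each setting C3 trans to C2.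
3. Each acid, ring B first, comes from a flavanone by oxidative 6→5 ring contraction: the benzo carbon C4a shifts from C4 to C3, and the C4 carbonyl carbon is pushed out of the ring as the carboxylate that later leaves as CO2.
4. Enabling feature: in ring B, O1–C2(H)(4-oxyphenyl)–C3 fused at C3a/C7a is the O1–C2–C3/C4a–C8a unit of a flavanone, and C3 bears a C-linked aryl group exactly where the expelled carbonyl carbon can serve as a leaving carboxyl; rings A and C repeat the pattern.
5. The flavanones come from three chromones by asymmetric conjugate addition of 4-methoxyphenylboronic acid with Pd(OCOCF3)2/t-BuPyOX (C2: R for ring B, S for rings A and C). Ring order: pyranone rings, then furan rings B, C and A by contraction, then B–C union, then the stilbene.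

Key step: step 3

Assumption: (S)-t-BuPyOX is taken to give the (2R)-flavanone and (R)-t-BuPyOX the (2S)-flavanone, by analogy with the sense of induction on cyclic enones; if the facial preference is the reverse, the two ligand enantiomers are exchanged and nothing else changes.

**Route**

Step 1
Reactants: 1 1-(4-chloro-2-hydroxyphenyl)ethan-1-one
Product: 3 7-chloro-4H-chromen-4-one, via enaminone 2 (not isolated)
Conditions: DMF-DMA (1.5 equiv), toluene, 100 °C; evaporate; then conc. HCl, CH2Cl2, 40 °C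
Reagents that add atoms: N,N-dimethylformamide dimethyl acetal, COC(OC)N(C)C
Why: Standard chromone synthesis: condensation of the methyl ketone with the amide acetal gives the enaminone, and acid closes the pyranone ring by oxa-Michael addition of the phenol and loss of dimethylamine.

Step 2
Reactants: 3 7-chloro-4H-chromen-4-one; 4 (4-methoxyphenyl)boronic acid
Product: 5 (2R)-7-chloro-2-(4-methoxyphenyl)-2,3-dihydro-4H-chromen-4-one
Conditions: 4 (2 equiv), Pd(OCOCF3)2 (5 mol%), (S)-t-BuPyOX (6 mol%), NH4PF6 (30 mol%), H2O (5 equiv), ClCH2CH2Cl, 60 °C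
Reagents that add atoms: none
Why: Asymmetric conjugate addition of an arylboronic acid to a chromone under divalent-palladium catalysis with Pd(OCOCF3)2/(S)-t-BuPyOX, in which the aryl–palladium species adds to C2 on the enone face selected by the tert-butyl oxazoline ligand (sets C2 as R) and the aryl chloride stays inert because no zerovalent palladium is formed.

Step 3
Reactants: 5 (2R)-7-chloro-2-(4-methoxyphenyl)-2,3-dihydro-4H-chromen-4-one
Product: 7 methyl (2R,3R)-6-chloro-2-(4-methoxyphenyl)-2,3-dihydro-1-benzofuran-3-carboxylate, via methyl enol ether 6 (not isolated)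
Conditions: PhI(OAc)2 (1.2 equiv), conc. H2SO4 (0.3 equiv), HC(OMe)3, 20 °C; then aq. NaHCO3
Reagents that add atoms: trimethyl orthoformate, COC(OC)OC; water, O
Why: Hypervalent-iodine oxidative rearrangement of a flavanone in trimethyl orthoformate, the known ring contraction to methyl trans-2-aryl-2,3-dihydrobenzofuran-3-carboxylates: acid and orthoformate convert ketone 5 into enol ether 6, PhI(OAc)2 adds to C3 anti to the C2 aryl group while methanol caps C4 as the dimethyl ketal, and the benzo carbon C4a then shifts from C4 to C3 with loss of iodobenzene, leaving a dimethoxycarbenium ion that is hydrolysed to the ester. Ring B is closed in this shift by ipso attack of the benzo ring on C3 through a three-membered phenonium bridge followed by cleavage of the old C4–C4a bond, so the six-membered pyranone ring O1–C2–C3–C4–C4a–C8a becomes the five-membered ring O1–C2–C3–C3a–C7a and C4 becomes the exocyclic carboxyl carbon. C2 is not involved and should keep its R configuration; the new C3 centre is set by the substrate, because the equatorial C3–I bond lies antiperiplanar to C4–C4a and migration with inversion at C3 places the carboxylate trans to the C2 aryl group. The step needs migration of the benzo ring in preference to a 2→3 shift of the anisyl group (isoflavone) and to dehydrogenation (flavone); the two methoxy groups on C4 stabilise the cation that only the C4-bound aryl shift leaves behind, and the chair-like ring holds this ring bond, not the C2–aryl bond, anti to iodine. The closest precedent is the same ring contraction of optically active flavanones that carry alkoxyaryl groups at C2.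

Step 4
Reactants: 7 methyl (2R,3R)-6-chloro-2-(4-methoxyphenyl)-2,3-dihydro-1-benzofuran-3-carboxylate
Product: 8 (2R,3R)-6-chloro-2-(4-methoxyphenyl)-2,3-dihydro-1-benzofuran-3-carboxylic acid
Conditions: LiOH·H2O (3 equiv), THF/MeOH/H2O (3:1:1), 20 °C; then 1 M HCl
Reagents that add atoms: lithium hydroxide, [Li+].[OH-]
Why: Saponification of a methyl ester (BAc2); the trans acid is the thermodynamic C3 epimer and C2 is not acidic, so the C2 configuration is carried on unchanged.

Step 5
Reactants: 9 1-bromo-3,5-dimethoxybenzene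
Product: 11 1-(2-bromo-6-hydroxy-4-methoxyphenyl)ethan-1-one, via dimethoxy ketone 10 (not isolated)
Conditions: AcCl (1.1 equiv), AlCl3 (3 equiv), CH2Cl2, 0 → 40 °C; then ice/1 M HCl
Reagents that add atoms: acetyl chloride, CC(Cl)=O
Why: Friedel–Crafts acylation at C2 (para to one methoxy group; the position between the two methoxy groups is more hindered), followed in the same pot by chelation-controlled cleavage with AlCl3 of the methoxy group ortho to the new ketone.

Step 6
Reactants: 11 1-(2-bromo-6-hydroxy-4-methoxyphenyl)ethan-1-one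
Product: 13 5-bromo-7-methoxy-4H-chromen-4-one, via enaminone 12 (not isolated)
Conditions: DMF-DMA (1.5 equiv), toluene, 100 °C; evaporate; then conc. HCl, CH2Cl2, 40 °C
Reagents that add atoms: N,N-dimethylformamide dimethyl acetal, COC(OC)N(C)C
Why: Same enaminone condensation and acid-promoted oxa-Michael cyclisation with loss of dimethylamine as in step 1.

Step 7
Reactants: 13 5-bromo-7-methoxy-4H-chromen-4-one; 4 (4-methoxyphenyl)boronic acid
Product: 14 (2S)-5-bromo-7-methoxy-2-(4-methoxyphenyl)-2,3-dihydro-4H-chromen-4-one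
Conditions: 4 (2 equiv), Pd(OCOCF3)2 (5 mol%), (R)-t-BuPyOX (6 mol%), NH4PF6 (30 mol%), H2O (5 equiv), ClCH2CH2Cl, 60 °C
Reagents that add atoms: none
Why: Asymmetric conjugate addition of the arylboronic acid to the chromone as in step 2 but with the mirror-image ligand, which should set C2 as S; the aryl bromide is tolerated because palladium stays divalent.

Step 8
Reactants: 14 (2S)-5-bromo-7-methoxy-2-(4-methoxyphenyl)-2,3-dihydro-4H-chromen-4-one
Product: 16 methyl (2S,3S)-4-bromo-6-methoxy-2-(4-methoxyphenyl)-2,3-dihydro-1-benzofuran-3-carboxylate, via methyl enol ether 15 (not isolated)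
Conditions: PhI(OAc)2 (1.2 equiv), conc. H2SO4 (0.3 equiv), HC(OMe)3, 20 °C; then aq. NaHCO3
Reagents that add atoms: trimethyl orthoformate, COC(OC)OC; water, O
Why: Hypervalent-iodine ring contraction of a flavanone as in step 3, here forming ring C; the 7-methoxy group para to the migrating carbon should raise its migratory aptitude, C2 keeps its S configuration and the ester is placed trans by the antiperiplanar shift.

Step 9
Reactants: 8 (2R,3R)-6-chloro-2-(4-methoxyphenyl)-2,3-dihydro-1-benzofuran-3-carboxylic acid; 16 methyl (2S,3S)-4-bromo-6-methoxy-2-(4-methoxyphenyl)-2,3-dihydro-1-benzofuran-3-carboxylate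
Product: 17 methyl (2S,3S)-4-[(2R,3R)-6-chloro-2-(4-methoxyphenyl)-2,3-dihydro-1-benzofuran-3-yl]-6-methoxy-2-(4-methoxyphenyl)-2,3-dihydro-1-benzofuran-3-carboxylate
Conditions: 8 (1.3 equiv), 16 (1.0 equiv), Ir[dF(CF3)ppy]2(dtbbpy)PF6 (2 mol%), NiCl2·glyme (10 mol%), dtbbpy (15 mol%), Cs2CO3 (1.5 equiv), DMF, blue LEDs (450 nm), 25 °C
Reagents that add atoms: none
Why: Metallaphotoredox decarboxylative sp3–sp2 arylation: the cesium carboxylate is oxidised by excited Ir[dF(CF3)ppy]2(dtbbpy)PF6 and loses CO2, the benzylic C3 radical is captured by the aryl–nickel species formed from NiCl2·glyme/dtbbpy and bromide 16, and reductive elimination on the face opposite the C2 anisyl group should give the 2,3-trans ring B, while the aryl chloride does not add to nickel under these conditions.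

Step 10
Reactants: 17 methyl (2S,3S)-4-[(2R,3R)-6-chloro-2-(4-methoxyphenyl)-2,3-dihydro-1-benzofuran-3-yl]-6-methoxy-2-(4-methoxyphenyl)-2,3-dihydro-1-benzofuran-3-carboxylate
Product: 18 (2S,3S)-4-[(2R,3R)-6-chloro-2-(4-methoxyphenyl)-2,3-dihydro-1-benzofuran-3-yl]-6-methoxy-2-(4-methoxyphenyl)-2,3-dihydro-1-benzofuran-3-carboxylic acid
Conditions: LiOH·H2O (5 equiv), THF/MeOH/H2O (3:1:1), 50 °C; then 1 M HCl
Reagents that add atoms: lithium hydroxide, [Li+].[OH-]
Why: Saponification of the hindered methyl ester; any epimerisation at C3 of ring C is without consequence because this centre is reset in step 11, and the four other stereocentres are not acidic.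

Step 11
Reactants: 18 (2S,3S)-4-[(2R,3R)-6-chloro-2-(4-methoxyphenyl)-2,3-dihydro-1-benzofuran-3-yl]-6-methoxy-2-(4-methoxyphenyl)-2,3-dihydro-1-benzofuran-3-carboxylic acid; 9 1-bromo-3,5-dimethoxybenzene
Product: 19 (2S,3S)-4-[(2R,3R)-6-chloro-2-(4-methoxyphenyl)-2,3-dihydro-1-benzofuran-3-yl]-3-(3,5-dimethoxyphenyl)-6-methoxy-2-(4-methoxyphenyl)-2,3-dihydro-1-benzofuran
Conditions: 9 (2 equiv), Ir[dF(CF3)ppy]2(dtbbpy)PF6 (2 mol%), NiCl2·glyme (10 mol%), dtbbpy (15 mol%), Cs2CO3 (1.5 equiv), DMF, blue LEDs (450 nm), 25 °C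
Reagents that add atoms: none
Why: Second metallaphotoredox decarboxylative arylation of the same type as step 9, in which the C3 radical of ring C is arylated on the face opposite its C2 anisyl group (sets C3 as S, trans) and the unhindered bromide 9 reacts in preference to the aryl chloride.

Step 12
Reactants: 20 1-(2-hydroxy-3-methoxyphenyl)ethan-1-one
Product: 21 1-(5-chloro-2-hydroxy-3-methoxyphenyl)ethan-1-one
Conditions: NCS (1.05 equiv), MeCN, 50 °C
Reagents that add atoms: N-chlorosuccinimide, O=C1CCC(=O)N1Cl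
Why: Electrophilic aromatic chlorination directed para to the phenol, a position that is also meta to the acetyl group.

Step 13
Reactants: 21 1-(5-chloro-2-hydroxy-3-methoxyphenyl)ethan-1-one
Product: 23 6-chloro-8-methoxy-4H-chromen-4-one, via enaminone 22 (not isolated)
Conditions: DMF-DMA (1.5 equiv), toluene, 100 °C; evaporate; then conc. HCl, CH2Cl2, 40 °C
Reagents that add atoms: N,N-dimethylformamide dimethyl acetal, COC(OC)N(C)C
Why: Same enaminone condensation and acid-promoted cyclisation to the chromone as in step 1.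

Step 14
Reactants: 23 6-chloro-8-methoxy-4H-chromen-4-one; 4 (4-methoxyphenyl)boronic acid
Product: 24 (2S)-6-chloro-8-methoxy-2-(4-methoxyphenyl)-2,3-dihydro-4H-chromen-4-one
Conditions: 4 (2 equiv), Pd(OCOCF3)2 (5 mol%), (R)-t-BuPyOX (6 mol%), NH4PF6 (30 mol%), H2O (5 equiv), ClCH2CH2Cl, 60 °C
Reagents that add atoms: none
Why: Asymmetric conjugate addition of the arylboronic acid to the chromone as in step 7, with the ligand enantiomer that should set C2 as S.

Step 15
Reactants: 24 (2S)-6-chloro-8-methoxy-2-(4-methoxyphenyl)-2,3-dihydro-4H-chromen-4-one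
Product: 26 methyl (2S,3S)-5-chloro-7-methoxy-2-(4-methoxyphenyl)-2,3-dihydro-1-benzofuran-3-carboxylate, via methyl enol ether 25 (not isolated)
Conditions: PhI(OAc)2 (1.2 equiv), conc. H2SO4 (0.3 equiv), HC(OMe)3, 20 °C; then aq. NaHCO3
Reagents that add atoms: trimethyl orthoformate, COC(OC)OC; water, O
Why: Hypervalent-iodine ring contraction of a flavanone as in step 3, here forming ring A; C2 keeps its S configuration and the ester is placed trans by the antiperiplanar shift of the benzo carbon.

Step 16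
Reactants: 26 methyl (2S,3S)-5-chloro-7-methoxy-2-(4-methoxyphenyl)-2,3-dihydro-1-benzofuran-3-carboxylate
Product: 27 (2S,3S)-5-chloro-7-methoxy-2-(4-methoxyphenyl)-2,3-dihydro-1-benzofuran-3-carboxylic acid
Conditions: LiOH·H2O (3 equiv), THF/MeOH/H2O (3:1:1), 20 °C; then 1 M HCl
Reagents that add atoms: lithium hydroxide, [Li+].[OH-]
Why: Saponification of a methyl ester (BAc2) without effect on the non-acidic C2 centre.

Step 17
Reactants: 27 (2S,3S)-5-chloro-7-methoxy-2-(4-methoxyphenyl)-2,3-dihydro-1-benzofuran-3-carboxylic acid; 9 1-bromo-3,5-dimethoxybenzene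
Product: 28 (2S,3S)-5-chloro-3-(3,5-dimethoxyphenyl)-7-methoxy-2-(4-methoxyphenyl)-2,3-dihydro-1-benzofuran
Conditions: 9 (1.5 equiv), Ir[dF(CF3)ppy]2(dtbbpy)PF6 (2 mol%), NiCl2·glyme (10 mol%), dtbbpy (15 mol%), Cs2CO3 (1.5 equiv), DMF, blue LEDs (450 nm), 25 °C
Reagents that add atoms: none
Why: Metallaphotoredox decarboxylative arylation as in step 9, with arylation of the C3 radical opposite the C2 anisyl group (sets C3 as S, trans) and the aryl chloride left untouched.

Step 18
Reactants: 28 (2S,3S)-5-chloro-3-(3,5-dimethoxyphenyl)-7-methoxy-2-(4-methoxyphenyl)-2,3-dihydro-1-benzofuran; 29 potassium ethenyltrifluoroborate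
Product: 30 (2S,3S)-3-(3,5-dimethoxyphenyl)-5-ethenyl-7-methoxy-2-(4-methoxyphenyl)-2,3-dihydro-1-benzofuran
Conditions: 29 (1.5 equiv), Pd(OAc)2 (5 mol%), RuPhos (10 mol%), K2CO3 (3 equiv), toluene/H2O (10:1), 90 °C
Reagents that add atoms: none
Why: Suzuki–Miyaura vinylation of an electron-rich aryl chloride with a vinyltrifluoroborate, for which the bulky dialkylbiarylphosphine makes oxidative addition feasible; no stereocentre is touched.

Step 19
Reactants: 19 (2S,3S)-4-[(2R,3R)-6-chloro-2-(4-methoxyphenyl)-2,3-dihydro-1-benzofuran-3-yl]-3-(3,5-dimethoxyphenyl)-6-methoxy-2-(4-methoxyphenyl)-2,3-dihydro-1-benzofuran; 30 (2S,3S)-3-(3,5-dimethoxyphenyl)-5-ethenyl-7-methoxy-2-(4-methoxyphenyl)-2,3-dihydro-1-benzofuran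
Product: 31 nona-O-methyl ether of the target (E-stilbene joining C5 of ring A to C6 of ring B)
Conditions: 19 (1.0 equiv), 30 (1.2 equiv), Pd2(dba)3 (2.5 mol%), P(t-Bu)3 (10 mol%), Cs2CO3 (1.2 equiv), 1,4-dioxane, 110 °C
Reagents that add atoms: none
Why: Mizoroki–Heck reaction of an aryl chloride with a styrene using Pd2(dba)3/P(t-Bu)3, in which syn carbopalladation at the terminal alkene carbon and syn β-hydride elimination should give the E-stilbene.

Step 20
Reactants: 31 nona-O-methyl ether of the target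
Product: 32 CNP0265934.1 (target)
Conditions: BBr3 (25 equiv), CH2Cl2, −78 → 20 °C; then H2O, aq. NaHCO3, work-up under argon
Reagents that add atoms: none
Why: Lewis-acid O-demethylation of aryl methyl ethers with BBr3; the three trans-dihydrobenzofurans are the thermodynamic isomers and no arene is placed to cyclise onto the stilbene, so the skeleton and the six stereocentres should survive.

**Compound list**

1 | 1-(4-chloro-2-hydroxyphenyl)ethan-1-one | CC(=O)c1ccc(Cl)cc1O | starting material
2 | (E)-1-(4-chloro-2-hydroxyphenyl)-3-(dimethylamino)prop-2-en-1-one | CN(C)/C=C/C(=O)c1ccc(Cl)cc1O | intermediate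
3 | 7-chloro-4H-chromen-4-one | O=c1ccoc2cc(Cl)ccc12 | intermediate
4 | (4-methoxyphenyl)boronic acid | COc1ccc(B(O)O)cc1 | starting material
5 | (2R)-7-chloro-2-(4-methoxyphenyl)-2,3-dihydro-4H-chromen-4-one | Clc1ccc2c(c1)O[C@@H](c1ccc(OC)cc1)CC2=O | intermediate
6 | (2R)-7-chloro-4-methoxy-2-(4-methoxyphenyl)-2H-chromene | Clc1ccc2c(c1)O[C@@H](c1ccc(OC)cc1)C=C2OC | intermediate
7 | methyl (2R,3R)-6-chloro-2-(4-methoxyphenyl)-2,3-dihydro-1-benzofuran-3-carboxylate | Clc1ccc2c(c1)O[C@@H](c1ccc(OC)cc1)[C@@H]2C(=O)OC | intermediate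
8 | (2R,3R)-6-chloro-2-(4-methoxyphenyl)-2,3-dihydro-1-benzofuran-3-carboxylic acid | Clc1ccc2c(c1)O[C@@H](c1ccc(OC)cc1)[C@@H]2C(O)=O | intermediate
9 | 1-bromo-3,5-dimethoxybenzene | COc1cc(Br)cc(OC)c1 | starting material
10 | 1-(2-bromo-4,6-dimethoxyphenyl)ethan-1-one | CC(=O)c1c(Br)cc(OC)cc1OC | intermediate
11 | 1-(2-bromo-6-hydroxy-4-methoxyphenyl)ethan-1-one | CC(=O)c1c(Br)cc(OC)cc1O | intermediate
12 | (E)-1-(2-bromo-6-hydroxy-4-methoxyphenyl)-3-(dimethylamino)prop-2-en-1-one | CN(C)/C=C/C(=O)c1c(Br)cc(OC)cc1O | intermediate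
13 | 5-bromo-7-methoxy-4H-chromen-4-one | O=c1ccoc2cc(OC)cc(Br)c12 | intermediate
14 | (2S)-5-bromo-7-methoxy-2-(4-methoxyphenyl)-2,3-dihydro-4H-chromen-4-one | Brc1cc(OC)cc2c1C(=O)C[C@@H](c1ccc(OC)cc1)O2 | intermediate
15 | (2S)-5-bromo-4,7-dimethoxy-2-(4-methoxyphenyl)-2H-chromene | Brc1cc(OC)cc2c1C(OC)=C[C@@H](c1ccc(OC)cc1)O2 | intermediate
16 | methyl (2S,3S)-4-bromo-6-methoxy-2-(4-methoxyphenyl)-2,3-dihydro-1-benzofuran-3-carboxylate | Brc1cc(OC)cc2c1[C@H](C(=O)OC)[C@@H](c1ccc(OC)cc1)O2 | intermediate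
17 | methyl (2S,3S)-4-[(2R,3R)-6-chloro-2-(4-methoxyphenyl)-2,3-dihydro-1-benzofuran-3-yl]-6-methoxy-2-(4-methoxyphenyl)-2,3-dihydro-1-benzofuran-3-carboxylate | Clc1ccc2c(c1)O[C@@H](c1ccc(OC)cc1)[C@@H]2c1cc(OC)cc2c1[C@H](C(=O)OC)[C@@H](c1ccc(OC)cc1)O2 | intermediate
18 | (2S,3S)-4-[(2R,3R)-6-chloro-2-(4-methoxyphenyl)-2,3-dihydro-1-benzofuran-3-yl]-6-methoxy-2-(4-methoxyphenyl)-2,3-dihydro-1-benzofuran-3-carboxylic acid | Clc1ccc2c(c1)O[C@@H](c1ccc(OC)cc1)[C@@H]2c1cc(OC)cc2c1[C@H](C(O)=O)[C@@H](c1ccc(OC)cc1)O2 | intermediate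
19 | (2S,3S)-4-[(2R,3R)-6-chloro-2-(4-methoxyphenyl)-2,3-dihydro-1-benzofuran-3-yl]-3-(3,5-dimethoxyphenyl)-6-methoxy-2-(4-methoxyphenyl)-2,3-dihydro-1-benzofuran | Clc1ccc2c(c1)O[C@@H](c1ccc(OC)cc1)[C@@H]2c1cc(OC)cc2c1[C@H](c1cc(OC)cc(OC)c1)[C@@H](c1ccc(OC)cc1)O2 | intermediate
20 | 1-(2-hydroxy-3-methoxyphenyl)ethan-1-one | CC(=O)c1cccc(OC)c1O | starting material
21 | 1-(5-chloro-2-hydroxy-3-methoxyphenyl)ethan-1-one | CC(=O)c1cc(Cl)cc(OC)c1O | intermediate
22 | (E)-1-(5-chloro-2-hydroxy-3-methoxyphenyl)-3-(dimethylamino)prop-2-en-1-one | CN(C)/C=C/C(=O)c1cc(Cl)cc(OC)c1O | intermediate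
23 | 6-chloro-8-methoxy-4H-chromen-4-one | O=c1ccoc2c(OC)cc(Cl)cc12 | intermediate
24 | (2S)-6-chloro-8-methoxy-2-(4-methoxyphenyl)-2,3-dihydro-4H-chromen-4-one | COc1ccc([C@H]2Oc3c(OC)cc(Cl)cc3C(=O)C2)cc1 | intermediate
25 | (2S)-6-chloro-4,8-dimethoxy-2-(4-methoxyphenyl)-2H-chromene | COc1ccc([C@H]2Oc3c(OC)cc(Cl)cc3C(OC)=C2)cc1 | intermediate
26 | methyl (2S,3S)-5-chloro-7-methoxy-2-(4-methoxyphenyl)-2,3-dihydro-1-benzofuran-3-carboxylate | COc1ccc([C@H]2Oc3c(OC)cc(Cl)cc3[C@@H]2C(=O)OC)cc1 | intermediate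
27 | (2S,3S)-5-chloro-7-methoxy-2-(4-methoxyphenyl)-2,3-dihydro-1-benzofuran-3-carboxylic acid | COc1ccc([C@H]2Oc3c(OC)cc(Cl)cc3[C@@H]2C(O)=O)cc1 | intermediate
28 | (2S,3S)-5-chloro-3-(3,5-dimethoxyphenyl)-7-methoxy-2-(4-methoxyphenyl)-2,3-dihydro-1-benzofuran | COc1ccc([C@H]2Oc3c(OC)cc(Cl)cc3[C@@H]2c2cc(OC)cc(OC)c2)cc1 | intermediate
29 | potassium ethenyltrifluoroborate | C=C[B-](F)(F)F.[K+] | starting material
30 | (2S,3S)-3-(3,5-dimethoxyphenyl)-5-ethenyl-7-methoxy-2-(4-methoxyphenyl)-2,3-dihydro-1-benzofuran | COc1ccc([C@H]2Oc3c(OC)cc(C=C)cc3[C@@H]2c2cc(OC)cc(OC)c2)cc1 | intermediate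
31 | nona-O-methyl ether of the target | COc1ccc([C@H]2Oc3c(OC)cc(/C=C/c4ccc5c(c4)O[C@@H](c4ccc(OC)cc4)[C@@H]5c4cc(OC)cc5c4[C@H](c4cc(OC)cc(OC)c4)[C@@H](c4ccc(OC)cc4)O5)cc3[C@@H]2c2cc(OC)cc(OC)c2)cc1 | intermediate
32 | CNP0265934.1 | Oc1ccc([C@H]2Oc3c(O)cc(/C=C/c4ccc5c(c4)O[C@@H](c4ccc(O)cc4)[C@@H]5c4cc(O)cc5c4[C@H](c4cc(O)cc(O)c4)[C@@H](c4ccc(O)cc4)O5)cc3[C@@H]2c2cc(O)cc(O)c2)cc1 | target

**Step count and risks**

Total step count: 20. Longest linear sequence: 9 steps (for example 9 → 32 through steps 5–11, 19 and 20).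

Steps most likely to fail:

Step 9. Oxidative addition to nickel at the ortho-substituted bromide 16 and capture of the secondary benzylic radical are both slowed by crowding, so protodecarboxylation and dimerisation of the C3 radical of ring B may take over. The fallback sets out from 8 and 13 and comes back at 17. Acid 8 is coupled under the same Ir[dF(CF3)ppy]2(dtbbpy)PF6/NiCl2·glyme/dtbbpy conditions with the flat, carbonyl-activated bromide 13 to give 5-[(2R,3R)-6-chloro-2-(4-methoxyphenyl)-2,3-dihydro-1-benzofuran-3-yl]-7-methoxy-4H-chromen-4-one F1. Conjugate addition of 4 with Pd(OCOCF3)2/(R)-t-BuPyOX as in step 7 should then give the (2S)-flavanone F2, and the PhI(OAc)2/H2SO4/HC(OMe)3 ring contraction as in step 8 returns ester 17. Ring C is thus built on ring B instead of being brought in complete.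

Step 11. The C3 radical of ring C is flanked by the C2 aryl group and by the ring-B substituent on C4; its capture by the aryl–nickel species formed from the electron-rich bromide 9 may be too slow, so that hydrogen-atom abstraction gives the 3-unsubstituted dihydrobenzofuran. The fallback sets out from 18 and comes back at 19. Acid 18 is esterified with N-hydroxytetrachlorophthalimide (DIC, DMAP cat., CH2Cl2) to the redox-active ester F3. F3 is coupled with commercial (3,5-dimethoxyphenyl)boronic acid in the nickel-catalysed decarboxylative Suzuki-type arylation of redox-active esters (NiCl2·6H2O, bathophenanthroline, Et3N, 1,4-dioxane/DMF, 75 °C). Here the aryl group reaches nickel by transmetalation and the radical is released by single-electron reduction of the ester close to the metal, with no light and no oxidative addition of an electron-rich bromide.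

Step 19. Slow oxidative addition of the unactivated aryl chloride at 110 °C may let the catalyst decompose to palladium black, and arylation at the internal alkene carbon would give the 1,1-diarylethene. The fallback sets out from 28 and comes back at 31. Suzuki–Miyaura coupling of 28 with an excess of commercial (E)-1,2-bis(4,4,5,5-tetramethyl-1,3,2-dioxaborolan-2-yl)ethene (Pd(OAc)2, SPhos, K3PO4, 1,4-dioxane/H2O, 80 °C) gives the (E)-alkenylboronate F4. A second Suzuki–Miyaura coupling of F4 with chloride 19 under the same conditions gives 31, with the E geometry fixed by the reagent.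

Further compounds

F1 | step 9 | 5-[(2R,3R)-6-chloro-2-(4-methoxyphenyl)-2,3-dihydro-1-benzofuran-3-yl]-7-methoxy-4H-chromen-4-one | Clc1ccc2c(c1)O[C@@H](c1ccc(OC)cc1)[C@@H]2c1cc(OC)cc2occc(=O)c12
F2 | step 9 | (2S)-5-[(2R,3R)-6-chloro-2-(4-methoxyphenyl)-2,3-dihydro-1-benzofuran-3-yl]-7-methoxy-2-(4-methoxyphenyl)-2,3-dihydro-4H-chromen-4-one | Clc1ccc2c(c1)O[C@@H](c1ccc(OC)cc1)[C@@H]2c1cc(OC)cc2c1C(=O)C[C@@H](c1ccc(OC)cc1)O2
F3 | step 11 | 4,5,6,7-tetrachloro-1,3-dioxoisoindolin-2-yl (2S,3S)-4-[(2R,3R)-6-chloro-2-(4-methoxyphenyl)-2,3-dihydro-1-benzofuran-3-yl]-6-methoxy-2-(4-methoxyphenyl)-2,3-dihydro-1-benzofuran-3-carboxylate | Clc1ccc2c(c1)O[C@@H](c1ccc(OC)cc1)[C@@H]2c1cc(OC)cc2c1[C@H](C(=O)ON1C(=O)c3c(Cl)c(Cl)c(Cl)c(Cl)c3C1=O)[C@@H](c1ccc(OC)cc1)O2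
F4 | step 19 | 2-[(E)-2-[(2S,3S)-3-(3,5-dimethoxyphenyl)-7-methoxy-2-(4-methoxyphenyl)-2,3-dihydro-1-benzofuran-5-yl]ethenyl]-4,4,5,5-tetramethyl-1,3,2-dioxaborolane | COc1ccc([C@H]2Oc3c(OC)cc(/C=C/B4OC(C)(C)C(C)(C)O4)cc3[C@@H]2c2cc(OC)cc(OC)c2)cc1
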